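Ring atoms: C6 (side-chain CH), C7 (C=CH2), C8 (allylic CHBr), C9 (CH2), C10 (CHBr), C11 (CMe2). The 1,3-array C8–C9–C10 of the cyclohexane is read as an opened cyclopropane, so the ring is disconnected to a bicyclo[3.1.0]hexane in which C8 and C10 are bonded. The precursor is the C7 spiro-epoxide of that bicycle. In one operation bromide opens its cyclopropylcarbinyl cation at C10. The cyclopentane C6–C7–C8–C10–C11 takes up C9, C10–Br forms with inversion (trans to the side chain), and a C7=C8 allylic alcohol appears. A double Sharpless epoxidation/reductive transposition then sets C8–O and the C3 carbinol, and bromide inverts C8.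

Key step: step 7

Assumption: spiro-epoxide 11 is drawn as the epimer from ylide attack anti to the cyclopropane CH2; the other epimer ionises to the same cation, so the two need not be separated.

Step 1
Reactants: 1 4,4-dimethylcyclopent-2-en-1-one
Product: 2 (1R)-4,4-dimethylcyclopent-2-en-1-ol
Conditions: (S)-Me-CBS (10 mol %), catecholborane, toluene, −78 °C; aq. NaOH work-up
Reagents that add atoms: none
Why: Corey–Bakshi–Shibata reduction is 1,2-selective on enones, and with the alkenyl arm acting as the larger group the (S)-catalyst should give the (R)-carbinol, which is the only source of absolute configuration for the ring.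

Step 2
Reactants: 2 (1R)-4,4-dimethylcyclopent-2-en-1-ol; 3 diiodomethane
Product: 4 (1S,2R,5R)-4,4-dimethylbicyclo[3.1.0]hexan-2-ol (OH cis to the cyclopropane CH2)
Conditions: Et2Zn, CH2I2, CH2Cl2, −10 to 0 °C
Reagents that add atoms: diiodomethane, ICI
Why: In the Simmons–Smith cyclopropanation (Furukawa variant) the zinc alkoxide directs CH2 (the future C9) to the face syn to OH, which fixes C8 and C10.

Step 3
Reactants: 4 (1S,2R,5R)-4,4-dimethylbicyclo[3.1.0]hexan-2-ol
Product: 5 (1S,5R)-4,4-dimethylbicyclo[3.1.0]hexan-2-one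
Conditions: Dess–Martin periodinane, CH2Cl2, rt
Reagents that add atoms: none
Why: Dess–Martin oxidation converts the secondary carbinol into the ketone under neutral conditions that leave the cyclopropane and its two stereocentres untouched.

Step 4
Reactants: 5 (1S,5R)-4,4-dimethylbicyclo[3.1.0]hexan-2-one; 6 methyl vinyl ketone
Product: 7 (1S,3S,5R)-4,4-dimethyl-3-(3-oxobutyl)bicyclo[3.1.0]hexan-2-one (chain trans to the cyclopropane CH2)
Conditions: KOt-Bu (10 mol %), t-BuOH/THF, 0 °C, slow addition of 6, early quench
Reagents that add atoms: methyl vinyl ketone, C=CC(C)=O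
Why: In this Michael addition C6 is the only enolisable position because the other α-carbon is the cyclopropane bridgehead, and both the approach of the acceptor and base equilibration place the new chain anti to the cyclopropane CH2.

Step 5
Reactants: 7 (1S,3S,5R)-4,4-dimethyl-3-(3-oxobutyl)bicyclo[3.1.0]hexan-2-one; 8 triethyl phosphonoacetate
Product: 9 ethyl (2E)-5-[(1S,3S,5R)-4,4-dimethyl-2-oxobicyclo[3.1.0]hexan-3-yl]-3-methylpent-2-enoate
Conditions: NaH, (EtO)2P(O)CH2CO2Et, THF, 0 °C to rt
Reagents that add atoms: triethyl phosphonoacetate, CCOC(=O)CP(=O)(OCC)OCC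
Why: Horner–Wadsworth–Emmons olefination should occur only at the unhindered methyl ketone (the ring ketone is flanked by the cyclopropane and by the branched C6 next to CMe2) and favours the E-enoate, the minor Z isomer being removed by chromatography.

Step 6
Reactants: 9 ethyl (2E)-5-[(1S,3S,5R)-4,4-dimethyl-2-oxobicyclo[3.1.0]hexan-3-yl]-3-methylpent-2-enoate; 10 trimethylsulfonium iodide
Product: 11 ethyl (2E)-5-[(1S,2S,3S,5R)-4,4-dimethylspiro[bicyclo[3.1.0]hexane-2,2'-oxiran]-3-yl]-3-methylpent-2-enoate (oxirane O on the side of the cyclopropane CH2)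
Conditions: Me3S+ I−, NaH, DMSO/THF, 0 °C to rt
Reagents that add atoms: trimethylsulfonium iodide, C[S+](C)C.[I-]
Why: In the Corey–Chaykovsky epoxidation the sulfonium methylide adds 1,2 to the remaining ketone anti to the cyclopropane CH2 and closes the oxirane, the β,β-disubstituted enoate is too poor an acceptor to compete, and the C7 configuration is erased again in step 7.

Step 7
Reactants: 11 ethyl (2E)-5-[(1S,2S,3S,5R)-4,4-dimethylspiro[bicyclo[3.1.0]hexane-2,2'-oxiran]-3-yl]-3-methylpent-2-enoate
Product: 12 ethyl (2E)-5-[(1R,5R)-5-bromo-2-(hydroxymethyl)-6,6-dimethylcyclohex-2-en-1-yl]-3-methylpent-2-enoate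
Conditions: MgBr2·OEt2 (3 equiv), Et2O/CH2Cl2, −40 to 0 °C; aq. NH4Cl
Reagents that add atoms: magnesium bromide etherate, [Mg+2].[Br-].[Br-].CCOCC
Why: MgBr2 ionises the oxirane C–O bond at the tertiary, cyclopropyl-flanked C7, the cyclopropylcarbinyl cation is delocalised into the C8–C10 zero bridge, and bromide attacks C10 from the side opposite to that bond, so that C7=C8 forms, the cyclopentane C6–C7–C8–C10–C11 takes up C9 and the oxygen ends as the allylic CH2OH. The closest known reaction type is the Julia cyclopropylcarbinyl-to-homoallyl bromide rearrangement, in the ring-enlarging form known from thujane-to-p-menthane and i-steroid openings. No ring is closed, because the six-membered ring arises by cleavage of the bond shared by the two rings of the bicyclo[3.1.0]hexane. The only new stereocentre, C10, is set by inversion and therefore by the cyclopropane configuration fixed in step 2, which places Br trans to the C6 side chain, a relation that a chair-like bromonium cyclisation does not deliver. The step needs internal (C8–C10) rather than external (C8–C9) cleavage and capture before a 1,2-hydride shift; this should be favoured because charge goes to the secondary C10 next to the quaternary C11 rather than to the primary C9, the β-oxygen raises the demand of the cation on the cyclopropane, and internal cleavage releases the whole bicyclic strain. The enoate keeps the side-chain alkene too electron-poor to intercept the cation.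

Step 8
Reactants: 12 ethyl (2E)-5-[(1R,5R)-5-bromo-2-(hydroxymethyl)-6,6-dimethylcyclohex-2-en-1-yl]-3-methylpent-2-enoate
Product: 13 (2E)-5-[(1R,5R)-5-bromo-2-(hydroxymethyl)-6,6-dimethylcyclohex-2-en-1-yl]-3-methylpent-2-en-1-ol
Conditions: DIBAL-H (3.5 equiv), CH2Cl2, −78 °C; Rochelle salt
Reagents that add atoms: none
Why: DIBAL-H reduces the conjugated ester 1,2 to the E-allylic alcohol at low temperature without touching the unactivated secondary bromide or either alkene.

Step 9
Reactants: 13 (2E)-5-[(1R,5R)-5-bromo-2-(hydroxymethyl)-6,6-dimethylcyclohex-2-en-1-yl]-3-methylpent-2-en-1-ol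
Product: 14 [(2S,3S)-3-{2-[(1S,2S,4R,6S)-4-bromo-1-(hydroxymethyl)-3,3-dimethyl-7-oxabicyclo[4.1.0]heptan-2-yl]ethyl}-3-methyloxiran-2-yl]methanol (ring oxirane anti to the side chain)
Conditions: Ti(Oi-Pr)4 (20 mol %), L-(+)-DET (24 mol %), t-BuOOH (3 equiv), 4 Å MS, CH2Cl2, −25 °C
Reagents that add atoms: tert-butyl hydroperoxide, CC(C)(C)OO
Why: In this double Sharpless asymmetric epoxidation both alkenes are primary allylic alcohols, and L-(+)-DET, which gives (2S,3S)-epoxides from geraniol-type E-alkenes, sets C3 and by the same facial rule attacks C7=C8 anti to the side chain, so the two C–O stereocentres that survive (C3, C8) are reagent-controlled.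

Step 10
Reactants: 14 the bis-epoxy diol of step 9
Product: 16 (3S)-5-[(1R,3R,5S)-3-bromo-5-hydroxy-2,2-dimethyl-6-methylidenecyclohexyl]-3-methylpent-1-en-3-ol, via bis-epoxy diiodide 15 (not isolated)
Conditions: PPh3, I2, imidazole, THF, 0 °C; then Zn dust, EtOH, 40 °C
Reagents that add atoms: iodine, II (iodine is present in 15 only)
Why: Appel-type iodination of the two primary epoxy carbinols, then zinc insertion and β-elimination (reductive epoxide opening, 1,3-transposition), unveils the vinyl carbinol and the C7 methylidene/C8 carbinol with retention at C3 and C8 because neither C–O bond is broken, and the neopentyl-type secondary bromide is inert to zinc.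

Step 11
Reactants: 16 (3S)-5-[(1R,3R,5S)-3-bromo-5-hydroxy-2,2-dimethyl-6-methylidenecyclohexyl]-3-methylpent-1-en-3-ol
Product: 17 (3S)-5-[(1S,3R,5R)-3,5-dibromo-2,2-dimethyl-6-methylidenecyclohexyl]-3-methylpent-1-en-3-ol
Conditions: CBr4 (1.1 equiv), PPh3 (1.1 equiv), CH2Cl2, −20 to 0 °C
Reagents that add atoms: carbon tetrabromide, BrC(Br)(Br)Br
Why: In the Appel bromination only the secondary allylic C8–OH should form a displaceable alkoxyphosphonium ion, SN2 attack of bromide inverts C8 so that Br ends cis to the side chain and trans to C10–Br, and the low temperature without added bromide salt limits SN2′ leakage and spares the tertiary C3–OH.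

Compound list
1 | 4,4-dimethylcyclopent-2-en-1-one | CC1(C)C=CC(=O)C1 | starting material
2 | (1R)-4,4-dimethylcyclopent-2-en-1-ol | O[C@H]1C=CC(C)(C)C1 | intermediate
3 | diiodomethane | ICI | starting material
4 | (1S,2R,5R)-4,4-dimethylbicyclo[3.1.0]hexan-2-ol | O[C@@H]1CC(C)(C)[C@@H]2C[C@H]12 | intermediate
5 | (1S,5R)-4,4-dimethylbicyclo[3.1.0]hexan-2-one | O=C1CC(C)(C)[C@@H]2C[C@H]12 | intermediate
6 | methyl vinyl ketone | C=CC(C)=O | starting material
7 | (1S,3S,5R)-4,4-dimethyl-3-(3-oxobutyl)bicyclo[3.1.0]hexan-2-one | O=C1[C@@H](CCC(C)=O)C(C)(C)[C@@H]2C[C@H]12 | intermediate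
8 | triethyl phosphonoacetate | CCOC(=O)CP(=O)(OCC)OCC | starting material
9 | ethyl (2E)-5-[(1S,3S,5R)-4,4-dimethyl-2-oxobicyclo[3.1.0]hexan-3-yl]-3-methylpent-2-enoate | O=C1[C@@H](CC/C(C)=C/C(=O)OCC)C(C)(C)[C@@H]2C[C@H]12 | intermediate
10 | trimethylsulfonium iodide | C[S+](C)C.[I-] | starting material
11 | ethyl (2E)-5-[(1S,2S,3S,5R)-4,4-dimethylspiro[bicyclo[3.1.0]hexane-2,2'-oxiran]-3-yl]-3-methylpent-2-enoate | C1O[C@@]12[C@@H](CC/C(C)=C/C(=O)OCC)C(C)(C)[C@@H]3C[C@H]23 | intermediate
12 | ethyl (2E)-5-[(1R,5R)-5-bromo-2-(hydroxymethyl)-6,6-dimethylcyclohex-2-en-1-yl]-3-methylpent-2-enoate | CCOC(=O)/C=C(\C)CC[C@@H]1C(CO)=CC[C@@H](Br)C1(C)C | intermediate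
13 | (2E)-5-[(1R,5R)-5-bromo-2-(hydroxymethyl)-6,6-dimethylcyclohex-2-en-1-yl]-3-methylpent-2-en-1-ol | OC/C=C(\C)CC[C@@H]1C(CO)=CC[C@@H](Br)C1(C)C | intermediate
14 | [(2S,3S)-3-{2-[(1S,2S,4R,6S)-4-bromo-1-(hydroxymethyl)-3,3-dimethyl-7-oxabicyclo[4.1.0]heptan-2-yl]ethyl}-3-methyloxiran-2-yl]methanol | OC[C@@H]1O[C@@]1(C)CC[C@@H]2[C@@]3(CO)O[C@H]3C[C@@H](Br)C2(C)C | intermediate
15 | bis-epoxy diiodide (both CH2OH groups of 14 replaced by CH2I, all other centres unchanged) | IC[C@@H]1O[C@@]1(C)CC[C@@H]2[C@@]3(CI)O[C@H]3C[C@@H](Br)C2(C)C | intermediate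
16 | (3S)-5-[(1R,3R,5S)-3-bromo-5-hydroxy-2,2-dimethyl-6-methylidenecyclohexyl]-3-methylpent-1-en-3-ol | C=C[C@@](C)(O)CC[C@@H]1C(=C)[C@@H](O)C[C@@H](Br)C1(C)C | intermediate
17 | (3S)-5-[(1S,3R,5R)-3,5-dibromo-2,2-dimethyl-6-methylidenecyclohexyl]-3-methylpent-1-en-3-ol | C=C[C@@](C)(O)CC[C@@H]1C(=C)[C@H](Br)C[C@@H](Br)C1(C)C | target

Total step count: 11. Longest linear sequence: 11 steps (1 to 17).

Steps most likely to fail

Step 7.
- **What may go wrong:** bromide may attack the less hindered cyclopropane CH2, which cleaves the external bond and gives no ring enlargement. It may also open the oxirane at its CH2 terminus, or the cation may undergo a 1,2-hydride shift to an aldehyde.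
- **Fallback (from 9, back at 12):** the oxygen is taken out of the ring-enlarging event and introduced afterwards by C–H oxidation.
- Wittig methylenation of 9 (Ph3PCH3Br, KOt-Bu, toluene, 60 °C) should give the vinylcyclopropane ethyl (2E)-5-[(1S,3S,5R)-4,4-dimethyl-2-methylidenebicyclo[3.1.0]hexan-3-yl]-3-methylpent-2-enoate F1.
- One equivalent of dry HBr (CH2Cl2, −40 °C) protonates the exocyclic methylene to the oxygen-free tertiary cyclopropylcarbinyl cation. The tertiary bromide and the alkene isomers re-ionise under these conditions, so the material should drain into the homoallylic bromide ethyl (2E)-5-[(1R,5R)-5-bromo-2,6,6-trimethylcyclohex-2-en-1-yl]-3-methylpent-2-enoate F2.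
- Allylic oxidation with catalytic SeO2 and t-BuOOH (NaBH4 work-up) should then hydroxylate the C7 methyl group. The competing ring position C6 is a hindered methine and the enoate alkene is deactivated. This gives 12.

Step 11.
- **What may go wrong:** allylic transposition, either by SN2′ attack at the exocyclic CH2 or by later bromide-induced isomerisation to the primary allylic bromide, and partial loss of inversion through ion pairing.
- **Fallback (from 16, back at 17):** C8–Br is formed by electrophilic instead of nucleophilic bromination.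
- Selective acetylation of the secondary alcohol (Ac2O, pyridine, 0 °C) should give (1S,5R)-5-bromo-3-[(3S)-3-hydroxy-3-methylpent-4-en-1-yl]-4,4-dimethyl-2-methylidenecyclohexyl acetate F3.
- Pd(0)-catalysed silylation of this allylic acetate with hexamethyldisilane (Pd(dba)2, LiCl, DMF) places silicon on the unhindered exocyclic terminus and gives the allylsilane (3S)-5-[(1R,5R)-5-bromo-6,6-dimethyl-2-(trimethylsilylmethyl)cyclohex-2-en-1-yl]-3-methylpent-1-en-3-ol F4.
- NBS (CH2Cl2, −78 °C) brominates C8 by SE2′ attack with loss of silicon, which regenerates the C7 methylidene regiospecifically. The C–Si bond should sit on the ring face opposite to the pseudoaxial C6 chain, so bromine enters anti to silicon on the face of the chain, as required for 17.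

Step 4.
- **What may go wrong:** slow C–C bond formation at the neopentyl-type C6, polymerisation of the acceptor, and follow-up intramolecular aldol closure of the 1,5-diketone.
- **Fallback (from 5, back at 7):** the conjugate addition is replaced by an SN2 alkylation with a masked ketone.
- The lithium enolate of 5 (LDA, THF/DMPU, −78 to 0 °C) is alkylated with 2-(2-iodoethyl)-2-methyl-1,3-dioxolane, again anti to the cyclopropane CH2, to give (1S,3S,5R)-4,4-dimethyl-3-[2-(2-methyl-1,3-dioxolan-2-yl)ethyl]bicyclo[3.1.0]hexan-2-one F5.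
- Mild hydrolysis (PPTS, wet acetone) then releases 7.

Further compounds
F1 | step 7 | ethyl (2E)-5-[(1S,3S,5R)-4,4-dimethyl-2-methylidenebicyclo[3.1.0]hexan-3-yl]-3-methylpent-2-enoate | C=C1[C@@H](CC/C(C)=C/C(=O)OCC)C(C)(C)[C@@H]2C[C@H]12
F2 | step 7 | ethyl (2E)-5-[(1R,5R)-5-bromo-2,6,6-trimethylcyclohex-2-en-1-yl]-3-methylpent-2-enoate | CCOC(=O)/C=C(\C)CC[C@@H]1C(C)=CC[C@@H](Br)C1(C)C
F3 | step 11 | (1S,5R)-5-bromo-3-[(3S)-3-hydroxy-3-methylpent-4-en-1-yl]-4,4-dimethyl-2-methylidenecyclohexyl acetate (C8 acetate of 16) | C=C[C@@](C)(O)CC[C@@H]1C(=C)[C@@H](OC(C)=O)C[C@@H](Br)C1(C)C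
F4 | step 11 | (3S)-5-[(1R,5R)-5-bromo-6,6-dimethyl-2-(trimethylsilylmethyl)cyclohex-2-en-1-yl]-3-methylpent-1-en-3-ol | C=C[C@@](C)(O)CC[C@@H]1C(C[Si](C)(C)C)=CC[C@@H](Br)C1(C)C
F5 | step 4 | (1S,3S,5R)-4,4-dimethyl-3-[2-(2-methyl-1,3-dioxolan-2-yl)ethyl]bicyclo[3.1.0]hexan-2-one | O=C1[C@@H](CCC2(C)OCCO2)C(C)(C)[C@@H]3C[C@H]13
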